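Both benzene rings of the target are 5-alkylresorcinols: oxygen on C3′ and C5′, the C14 tether on C1′, so oxygen sits on every second ring carbon, the imprint of a folded poly-β-carbonyl chain. Each ring is therefore disconnected at the C1′–C2′ bond, C2′ being the carbon that carries a removable ester. The precursor is a symmetrical, fully acyclic bis(3,5,7-trioxo ester) whose two C7 ketones are joined by fourteen methylenes. One base-mediated operation closes both ends by C2→C7 aldol condensation and aromatization, creating two rings and two C–C bonds with no protecting group. A C16 bis(Weinreb amide) and a dioxohexanoate trianion supply the precursor; saponification and decarboxylation finish the synthesis.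

Key step: step 4

Remark on the chemistry: the target has no stereogenic element (it is achiral), so only one stereoisomer exists and no step needs stereocontrol.

Remark on the design: the key-step precursor and product are atom-consistent (C30H46O10 → C30H42O8 + 2 H2O) and are kept unchanged, methyl esters included. Only the assembly of the precursor is changed: the C16 unit is delivered as a bis(Weinreb amide), so that each acylation stops at a stable tetrahedral adduct and needs no sacrificial trianion.

Step 1
Reactants: 1 dehydroacetic acid (3-acetyl-4-hydroxy-6-methyl-2H-pyran-2-one)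
Product: 3 methyl 3,5-dioxohexanoate, via methyl 2-acetyl-3,5-dioxohexanoate 2 (not isolated)
Conditions: Mg(OMe)2 (2 equiv), MeOH, reflux; then cold aq. HCl; vacuum distillation
Reagents that add atoms: methanol, CO (delivered as magnesium methoxide, CO[Mg]OC)
Why: Methoxide opens the lactone and the resulting triacylmethane 2 loses its acetyl group as methyl acetate by retro-Claisen cleavage, while magnesium chelation of the β,δ-diketo ester formed should stop further cleavage (alkoxide lactone opening/retro-Claisen deacetylation, a standard preparation of this ester).

Step 2
Reactants: 4 hexadecanedioic acid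
Product: 6 hexadecanedioic acid bis(N-methoxy-N-methylamide), via hexadecanedioyl bis(imidazolide) 5 (not isolated)
Conditions: CDI (2.2 equiv), THF, 40 °C; then MeNH(OMe)·HCl (2.5 equiv), rt
Reagents that add atoms: N,O-dimethylhydroxylamine hydrochloride, CNOC.Cl
Why: Activation of both carboxyl groups as acyl imidazoles followed by aminolysis with the hydroxylamine (carbonyldiimidazole amide coupling) is a routine, nearly neutral Weinreb amide preparation, and the saturated chain offers no competing site.

Step 3
Reactants: 3 methyl 3,5-dioxohexanoate (2.6 equiv, as its trilithio trianion); 6 hexadecanedioic acid bis(N-methoxy-N-methylamide)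
Product: 8 dimethyl 3,5,7,22,24,26-hexaoxooctacosanedioate, via twofold tetrahedral Weinreb adduct 7 (not isolated)
Conditions: 3, LDA (3 equiv per 3), THF, −78 → 0 °C; then 6, 0 °C → rt; poured into cold 1 M HCl
Reagents that add atoms: none
Why: In this Weinreb ketone synthesis with a 1,3,5-tricarbonyl trianion, the terminal C6 carbanion (the last formed and most nucleophilic site) adds to each amide carbonyl and the lithium-chelated adduct 7 persists until the cold acidic quench, so neither over-addition nor proton transfer from a newly formed active methylene should consume the nucleophile.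

Step 4
Reactants: 8 dimethyl 3,5,7,22,24,26-hexaoxooctacosanedioate
Product: 10 dimethyl 6,6'-(tetradecane-1,14-diyl)bis(2,4-dihydroxybenzoate), via twofold cyclic aldol adduct 9 (not isolated)
Conditions: aq. NaHCO3/Na2CO3 buffer (pH ≈ 9.2)/THF, rt, Ar; then 1 M HCl to pH 2
Reagents that add atoms: none
Why: In the weakly basic aqueous medium each triketo ester terminus is reversibly enolized, and the C2 carbanion (flanked by the ester and the C3 ketone) adds to the un-ionized C7 ketone to give the cyclic β-hydroxy ketone 9, which loses water by E1cB elimination and tautomerizes at C3 and C5 to the phenol, so aromatization drains every equilibrium toward the resorcylate. The closest known reaction type is the biomimetic aldol cyclization–aromatization of 3,5,7-triketo esters to 6-substituted 2,4-dihydroxybenzoates. Each of the two benzene rings is closed in the 6-(enolendo)-exo-trig mode, with one new ring bond per end (C2–C7 and C27–C22). The product has no stereocentre; the carbinol and ester-bearing carbons of 9 are transient and are erased on aromatization. The step needs mode selectivity for the C2→C7 aldol over C6→C1 Claisen closure (acylphloroglucinol) and over O-cyclization to pyranones: the methyl ester is the poorest electrophile of the chain, the alkoxide-free and magnesium-free buffer neither activates it nor holds the chain in a chelated Claisen geometry, and the strongly acidic dehydrating conditions that give pyranones are avoided. The two termini are insulated by fourteen methylenes and should react independently, and both phenol pairs emerge unprotected.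

Step 5
Reactants: 10 dimethyl 6,6'-(tetradecane-1,14-diyl)bis(2,4-dihydroxybenzoate)
Product: 12 bisnorstriatol [5,5'-(tetradecane-1,14-diyl)di(benzene-1,3-diol)], via twofold β-resorcylic acid 11 (not isolated)
Conditions: 4 M aq. KOH, 1,4-dioxane, reflux, Ar; then 6 M HCl to pH 1, 90 °C
Reagents that add atoms: none
Why: Hot concentrated alkali should force BAc2 saponification of the hindered resorcylate esters, and the liberated acids, with carboxyl ortho and para to hydroxyl, undergo the classical ipso-protodecarboxylation of 2,4-dihydroxybenzoic acids on warming in acid, the inert atmosphere protecting the electron-rich phenols.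

Compound list
1 | dehydroacetic acid (3-acetyl-4-hydroxy-6-methyl-2H-pyran-2-one) | CC(=O)C1=C(O)C=C(C)OC1=O | starting material
2 | methyl 2-acetyl-3,5-dioxohexanoate (ring-opened triacylmethane, keto form drawn; not isolated) | COC(=O)C(C(C)=O)C(=O)CC(C)=O | intermediate
3 | methyl 3,5-dioxohexanoate | COC(=O)CC(=O)CC(C)=O | intermediate
4 | hexadecanedioic acid | OC(=O)CCCCCCCCCCCCCCC(=O)O | starting material
5 | hexadecanedioyl bis(imidazolide), 1,16-di(1H-imidazol-1-yl)hexadecane-1,16-dione (not isolated) | O=C(CCCCCCCCCCCCCCC(=O)n1ccnc1)n1ccnc1 | intermediate
6 | hexadecanedioic acid bis(N-methoxy-N-methylamide) | CON(C)C(=O)CCCCCCCCCCCCCCC(=O)N(C)OC | intermediate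
7 | twofold tetrahedral Weinreb adduct, dimethyl 7,22-dihydroxy-7,22-bis[methoxy(methyl)amino]-3,5,24,26-tetraoxooctacosanedioate (present as its lithium chelate, drawn neutral; C7 and C22 unassigned; not isolated) | COC(=O)CC(=O)CC(=O)CC(O)(N(C)OC)CCCCCCCCCCCCCCC(O)(N(C)OC)CC(=O)CC(=O)CC(=O)OC | intermediate
8 | dimethyl 3,5,7,22,24,26-hexaoxooctacosanedioate (keto form drawn; largely enolized) | COC(=O)CC(=O)CC(=O)CC(=O)CCCCCCCCCCCCCCC(=O)CC(=O)CC(=O)CC(=O)OC | intermediate
9 | twofold cyclic aldol adduct, dimethyl 2,2'-(tetradecane-1,14-diyl)bis(2-hydroxy-4,6-dioxocyclohexane-1-carboxylate) (transient mixture of diastereomers; not isolated) | COC(=O)C1C(=O)CC(=O)CC1(O)CCCCCCCCCCCCCCC1(O)CC(=O)CC(=O)C1C(=O)OC | intermediate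
10 | dimethyl 6,6'-(tetradecane-1,14-diyl)bis(2,4-dihydroxybenzoate) | COC(=O)c1c(O)cc(O)cc1CCCCCCCCCCCCCCc1cc(O)cc(O)c1C(=O)OC | intermediate
11 | 6,6'-(tetradecane-1,14-diyl)bis(2,4-dihydroxybenzoic acid) (not isolated) | OC(=O)c1c(O)cc(O)cc1CCCCCCCCCCCCCCc1cc(O)cc(O)c1C(=O)O | intermediate
12 | bisnorstriatol, 5,5'-(tetradecane-1,14-diyl)di(benzene-1,3-diol) (achiral) | Oc1cc(O)cc(CCCCCCCCCCCCCCc2cc(O)cc(O)c2)c1 | target

Total step count: 5. Longest linear sequence: 4 steps (1 → 3 → 4 → 5, or 2 → 3 → 4 → 5); the two branches meet in step 3.

Steps most likely to fail

Step 4. One or both termini may cyclize in a competing mode (attack of C6 on the ester carbon, or O-cyclization to a pyranone) or stall at the aldol stage; with two independent ends this would give mixtures. The fallback sets out from 6 and comes back at 11. Commercial 2,2,6-trimethyl-4H-1,3-dioxin-4-one would be acetylated on its methyl carbon through the lithium dienolate (LiHMDS, THF, −78 °C; acetyl chloride) to 2,2-dimethyl-6-(2-oxopropyl)-4H-1,3-dioxin-4-one F1. Its dilithio dianion (LDA, THF, −78 °C) would be acylated at the terminal carbon by both amide groups of 6 to give 6,6'-(2,4,19,21-tetraoxodocosane-1,22-diyl)bis(2,2-dimethyl-4H-1,3-dioxin-4-one) F2. Triethylamine in CH2Cl2 should then close each end by aldol condensation of the dioxinone C5 onto the distal ketone. Here the carboxyl carbon lies trans to the side chain across the ring double bond and the C3 oxygen is locked in the acetonide, so Claisen closure and pyranone formation are structurally excluded. The product would be 5,5'-(tetradecane-1,14-diyl)bis(7-hydroxy-2,2-dimethyl-4H-1,3-benzodioxin-4-one) F3. Aqueous KOH/dioxane opens both acetonide-lactone rings with loss of acetone to 11, which is decarboxylated as in step 5.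

Step 3. The second acylation may remain incomplete because the polylithiated species aggregate and precipitate, or the strongly basic carbanion may induce loss of formaldehyde from the N-methoxy group instead of adding to the carbonyl. The fallback sets out from 6 and comes back at 8, attaching the ester carbon last. The dilithio dianion of acetylacetone (LDA, 2 equiv, THF, 0 °C) would be acylated at its terminal carbon by 6 to give hexacosane-2,4,6,21,23,25-hexaone F4. Lithiation of F4 to its hexaanion (LDA, THF, 0 °C) and carboxylation of both terminal methyl carbanions with CO2 should give 3,5,7,22,24,26-hexaoxooctacosanedioic acid F5 after cold acidification. Brief esterification of F5 with trimethylsilyldiazomethane in MeOH/toluene at 0 °C would return 8.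

Step 5. Acyl substitution at the doubly ortho-substituted, phenoxide-deactivated ester carbonyl may be sluggish, and the polyphenolate may oxidize in hot alkali. The fallback sets out from 10 and comes back at 11, attacking the methyl carbon instead of the carbonyl. Lithium iodide in refluxing pyridine under argon should cleave both O–methyl bonds by SN2 displacement while the phenols stay un-ionized, giving 11 as its lithium salt. Acidification and warming as in step 5 then complete the loss of CO2 to 12. This detour makes no compound outside the compound list (entry F0).

Further compounds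
F1 | step 4 | 2,2-dimethyl-6-(2-oxopropyl)-4H-1,3-dioxin-4-one | CC(=O)CC1=CC(=O)OC(C)(C)O1
F2 | step 4 | 6,6'-(2,4,19,21-tetraoxodocosane-1,22-diyl)bis(2,2-dimethyl-4H-1,3-dioxin-4-one) | CC1(C)OC(=O)C=C(CC(=O)CC(=O)CCCCCCCCCCCCCCC(=O)CC(=O)CC2=CC(=O)OC(C)(C)O2)O1
F3 | step 4 | 5,5'-(tetradecane-1,14-diyl)bis(7-hydroxy-2,2-dimethyl-4H-1,3-benzodioxin-4-one) | O=C1OC(C)(C)Oc2cc(O)cc(CCCCCCCCCCCCCCc3cc(O)cc4OC(C)(C)OC(=O)c34)c12
F4 | step 3 | hexacosane-2,4,6,21,23,25-hexaone | CC(=O)CC(=O)CC(=O)CCCCCCCCCCCCCCC(=O)CC(=O)CC(C)=O
F5 | step 3 | 3,5,7,22,24,26-hexaoxooctacosanedioic acid | OC(=O)CC(=O)CC(=O)CC(=O)CCCCCCCCCCCCCCC(=O)CC(=O)CC(=O)CC(=O)O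
F0 | step 5 | none | none
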